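The route rests on closing the γ-lactone last, by forming the bond between the lactone oxygen and C6 (germacrane numbering). Its precursor is a ten-membered carbocycle that carries a strained cis-5,6-epoxide beside C7, whose acrylate is still a tert-butyl ester. Acid lets the ester carbonyl open the epoxide at C6 in a 5-exo mode with loss of isobutene; this single operation closes the trans-fused lactone ring (O, C6, C7, C11, C12), inverts C6 and unveils the C5 hydroxyl. It exploits the threo O–C5–C6–O array next to C7. The epoxide stems from a hydroxyl-directed epoxidation of a (Z)-C5=C6 alkene formed by ring-closing metathesis after an asymmetric Barbier allylation.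

Key step: step 12

Remark: germacrane numbering is used (ring C1–C10; C11–C13 are the acrylate/lactone carbons on C7; C14 is the ester carbon on C10; C15 is the methylene on C4), and the ligand enantiomer in step 8 is taken to be the one that gives the 8R carbinol.

Step 1
Reactants: 1 acrolein; 2 tert-butyl acrylate
Product: 3 tert-butyl 3-hydroxy-2-methylenepent-4-enoate (racemic)
Conditions: DABCO (0.3 equiv), neat in excess 2, rt
Reagents that add atoms: none
Why: Morita–Baylis–Hillman reaction, in which the DABCO–acrylate zwitterion adds to the aldehyde carbon of the more electrophilic acrolein; the carbinol centre is racemic and is erased in step 2.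

Step 2
Reactants: 3
Product: 4 tert-butyl (2Z)-2-(bromomethyl)penta-2,4-dienoate
Conditions: PBr3 (0.4 equiv), Et2O, −10 to 0 °C
Reagents that add atoms: phosphorus tribromide, BrP(Br)Br
Why: Bromination of the Morita–Baylis–Hillman alcohol with allylic transposition (SN2') should deliver the fully conjugated primary bromide as the more stable 2Z isomer, in which the vinyl group is trans to the ester.

Step 3
Reactants: 5 myrcene
Product: 6 6,7-epoxymyrcene, 2,2-dimethyl-3-(3-methylidenepent-4-en-1-yl)oxirane (racemic)
Conditions: mCPBA (1.0 equiv), NaHCO3, CH2Cl2, 0 °C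
Reagents that add atoms: mCPBA, OOC(=O)c1cccc(Cl)c1
Why: Prilezhaev epoxidation, in which the electron-rich trisubstituted alkene should react well before the conjugated diene; the epoxide centre is racemic and is cleaved in step 4.

Step 4
Reactants: 6
Product: 8 4-methylenehex-5-enal, via myrcene-6,7-diol 7 (not isolated)
Conditions: H5IO6 (1.2 equiv), THF/H2O, 0 °C to rt
Reagents that add atoms: none
Why: Acidic hydrolysis of the epoxide to the glycol followed in the same flask by Malaprade cleavage, a known type of access to this dienal from myrcene.

Step 5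
Reactants: 9 trimethyl phosphonoacetate; 10 2-bromo-1,1-dimethoxyethane
Product: 11 methyl 2-(dimethoxyphosphoryl)-4,4-dimethoxybutanoate (racemic)
Conditions: NaH, DMF, 0 °C; then 10, NaI (cat.), 80 °C
Reagents that add atoms: none
Why: SN2 C-alkylation of the sodium salt of the phosphonoacetate, helped by iodide exchange on the sluggish β-alkoxy bromide; the new centre is racemic and becomes sp2 in step 6.

Step 6
Reactants: 11; 8
Product: 12 methyl (2E)-2-(2,2-dimethoxyethyl)-6-methylideneocta-2,7-dienoate
Conditions: NaH, THF, 0 °C; then 8, 0 °C to rt
Reagents that add atoms: none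
Why: Horner–Wadsworth–Emmons olefination, which with a stabilised phosphonate should favour the E enoate (ester trans to C2), the geometry that later puts C2 and C9 cis on the ring.

Step 7
Reactants: 12
Product: 13 methyl (2E)-6-methylidene-2-(2-oxoethyl)octa-2,7-dienoate
Conditions: Amberlyst-15, acetone/H2O (10:1), rt; used at once
Reagents that add atoms: water, O
Why: Mild acid-catalysed acetal hydrolysis on a sulfonic acid resin, chosen so that the β,γ-unsaturated aldehyde does not slip into conjugation.

Step 8
Reactants: 13; 4
Product: 15 1-tert-butyl 7-methyl (3R,4R,6E)-3-ethenyl-4-hydroxy-2-methylidene-6-(4-methylidenehex-5-en-1-ylidene)heptanedioate (syn adduct; C3 and C4 are the later C7 and C8), via trimethylsilyl ether 14 (not isolated)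
Conditions: CrCl2 (10 mol%), chiral 1,8-bis(4-isopropyl-2-oxazolinyl)carbazole ligand (12 mol%), Mn powder (2 equiv), TMSCl (1.5 equiv), i-Pr2NEt (0.3 equiv), THF, 0 °C to rt; then 1 M HCl, THF, 0 °C
Reagents that add atoms: none
Why: Catalytic enantioselective Nozaki–Hiyama–Kishi-type 2-(alkoxycarbonyl)allylation: after insertion of divalent chromium into the C–Br bond the allyl unit adds from its γ-carbon (C7) through a closed chair transition state in which the vinyl group, cis to the metal-bearing CH2, is axial, so the syn (7R,8R) adduct is expected, while the chiral ligand on chromium selects the aldehyde face; the silyl ether formed by TMSCl turnover is cleaved on acidic work-up, and the tert-butyl ester resists lactonisation onto O8.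

Step 9
Reactants: 15
Product: 16 tert-butyl 2-[(1R,2R,4E,9Z)-2-hydroxy-4-(methoxycarbonyl)-8-methylidenecyclodeca-4,9-dien-1-yl]prop-2-enoate (7R,8R; C5=C6 Z)
Conditions: second-generation Grubbs catalyst (10 mol%), 1,4-benzoquinone (20 mol%), toluene (1 mM), 80 °C
Reagents that add atoms: none
Why: Ring-closing metathesis between the C7 vinyl group and the monosubstituted end of the 1,3-diene with loss of ethene; the 1,1-disubstituted and ester-bearing alkenes are poor metathesis partners, and a ten-membered ring that already holds the ring-cis C1=C10 alkene should take up the new C5=C6 alkene only as the Z isomer.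

Step 10
Reactants: 16
Product: 17 (5S,6R,7R,8R)-cis-5,6-epoxide of 16 (epoxide oxygen on the alkene face that carries C8; 8-OH free)
Conditions: VO(acac)2 (5 mol%), t-BuOOH (1.5 equiv), CH2Cl2, 0 °C
Reagents that add atoms: tert-butyl hydroperoxide, CC(C)(C)OO
Why: Hydroxyl-directed epoxidation of a homoallylic alcohol: the vanadium-bound peroxide is delivered from O8 to the C5=C6 face on which C8 lies while H7 eclipses the alkene to avoid A(1,3) strain with C4, which sets the cis-(5S,6R)-epoxide; the electron-poor C1=C10 and C11=C13 alkenes and the undirected C4=C15 alkene should be left alone.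

Step 11
Reactants: 17; 18 angelic acid
Product: 20 8-O-angelate of 17 ((5S,6R,7R,8R)-epoxy tert-butyl ester), via angelic 2,4,6-trichlorobenzoic anhydride 19 (not isolated)
Conditions: 18, 2,4,6-trichlorobenzoyl chloride, Et3N, toluene, rt; then 17, 50 °C
Reagents that add atoms: none
Why: Esterification through the mixed anhydride (Yamaguchi-type acylation run without DMAP), conditions under which the Z geometry of the angelate should be kept; no stereocentre is touched and the epoxide meets only a weak base.

Step 12
Reactants: 20
Product: 21 CNP0163095.1, (5S,6S,7R,8R)-8-angeloyloxy-5-hydroxy-12,6-olide of germacra-1(10)E,4(15),11(13)-trien-14-oic acid methyl ester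
Conditions: (+)-camphor-10-sulfonic acid (0.5 equiv), dry CH2Cl2, 0 °C to rt
Reagents that add atoms: none
Why: The acid-activated cis-5,6-epoxide is opened at C6 by the carbonyl oxygen of the tert-butyl ester and the tert-butyl group then leaves as isobutene, so that epoxide strain drives the C6–O bond formation and the ester is converted directly into the lactone. The closest known reaction type is the acid-mediated cyclisation of γ,δ-epoxy tert-butyl esters to δ-hydroxy-γ-lactones. The lactone ring (O, C6, C7, C11, C12) closes in the 5-exo-tet mode. C6 is set by SN2 inversion (6R in 20 becomes 6S), so it is controlled by the epoxide configuration fixed in step 10, and this inversion places H6 trans to H7; C5 keeps its C–O bond and configuration and emerges as the free allylic alcohol. The step needs attack at C6 and not at the allylic C5 (6-endo): C11 can sit anti to the C6–O bond so that the ester carbonyl is in line for backside attack, a five-membered ring is formed, and in a cis-epoxide whose vinyl group is 2-substituted and part of the ten-membered ring the alkene cannot become coplanar with the breaking C5–O bond, so allylic assistance at C5 should be weak. It also needs the tert-butyl ester to react in preference to the other two esters: the methyl ester is remote and the angelate carbonyl lies on the epoxide-oxygen face of C6, where it cannot attack from the back.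

Compound list
1 | acrolein | C=CC=O | starting material
2 | tert-butyl acrylate | C=CC(=O)OC(C)(C)C | starting material
3 | tert-butyl 3-hydroxy-2-methylenepent-4-enoate (racemic) | C=CC(O)C(=C)C(=O)OC(C)(C)C | intermediate
4 | tert-butyl (2Z)-2-(bromomethyl)penta-2,4-dienoate | C=C/C=C(\CBr)C(=O)OC(C)(C)C | intermediate
5 | myrcene (7-methyl-3-methylideneocta-1,6-diene) | CC(C)=CCCC(=C)C=C | starting material
6 | 6,7-epoxymyrcene, 2,2-dimethyl-3-(3-methylidenepent-4-en-1-yl)oxirane (racemic) | CC1(C)OC1CCC(=C)C=C | intermediate
7 | myrcene-6,7-diol, 2-methyl-6-methylideneoct-7-ene-2,3-diol (racemic) | CC(C)(O)C(O)CCC(=C)C=C | intermediate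
8 | 4-methylenehex-5-enal | O=CCCC(=C)C=C | intermediate
9 | trimethyl phosphonoacetate | COC(=O)CP(=O)(OC)OC | starting material
10 | 2-bromo-1,1-dimethoxyethane | COC(OC)CBr | starting material
11 | methyl 2-(dimethoxyphosphoryl)-4,4-dimethoxybutanoate (racemic) | COC(OC)CC(C(=O)OC)P(=O)(OC)OC | intermediate
12 | methyl (2E)-2-(2,2-dimethoxyethyl)-6-methylideneocta-2,7-dienoate | COC(OC)C/C(C(=O)OC)=C\CCC(=C)C=C | intermediate
13 | methyl (2E)-6-methylidene-2-(2-oxoethyl)octa-2,7-dienoate | O=CC/C(C(=O)OC)=C\CCC(=C)C=C | intermediate
14 | O-trimethylsilyl ether of 15 (3R,4R,6E) | C=C(C(=O)OC(C)(C)C)[C@@H](C=C)[C@H](O[Si](C)(C)C)C/C(C(=O)OC)=C\CCC(=C)C=C | intermediate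
15 | 1-tert-butyl 7-methyl (3R,4R,6E)-3-ethenyl-4-hydroxy-2-methylidene-6-(4-methylidenehex-5-en-1-ylidene)heptanedioate | C=C(C(=O)OC(C)(C)C)[C@@H](C=C)[C@H](O)C/C(C(=O)OC)=C\CCC(=C)C=C | intermediate
16 | tert-butyl 2-[(1R,2R,4E,9Z)-2-hydroxy-4-(methoxycarbonyl)-8-methylidenecyclodeca-4,9-dien-1-yl]prop-2-enoate | C=C(C(=O)OC(C)(C)C)[C@@H]1[C@H](O)C/C(C(=O)OC)=C\CCC(=C)/C=C\1 | intermediate
17 | (5S,6R,7R,8R)-cis-5,6-epoxide of 16, 8-OH free | C=C(C(=O)OC(C)(C)C)[C@@H]1[C@H](O)C/C(C(=O)OC)=C\CCC(=C)[C@@H]2O[C@H]12 | intermediate
18 | angelic acid, (2Z)-2-methylbut-2-enoic acid | C/C=C(/C)C(=O)O | starting material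
19 | angelic 2,4,6-trichlorobenzoic anhydride | C/C=C(/C)C(=O)OC(=O)c1c(Cl)cc(Cl)cc1Cl | intermediate
20 | 8-O-angelate of 17, (5S,6R,7R,8R)-epoxy tert-butyl ester | C=C(C(=O)OC(C)(C)C)[C@@H]1[C@H](OC(=O)/C(C)=C\C)C/C(C(=O)OC)=C\CCC(=C)[C@@H]2O[C@H]12 | intermediate
21 | CNP0163095.1, (5S,6S,7R,8R)-8-angeloyloxy-5-hydroxy-12,6-olide of germacra-1(10)E,4(15),11(13)-trien-14-oic acid methyl ester | C=C1C(=O)O[C@H]2[C@H]1[C@H](OC(=O)/C(C)=C\C)C/C(C(=O)OC)=C\CCC(=C)[C@@H]2O | target

Total step count: 12. Longest linear sequence: 9 steps (steps 3, 4, 6, 7, 8, 9, 10, 11 and 12, from myrcene).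

Steps most likely to fail

Step 12. The process at risk is opening of the epoxide at the allylic carbon C5 to a six-membered lactone, or capture of the epoxide by the angelate carbonyl, under acid. The fallback leaves the acid out and sets out from 17. NaH (0.2 equiv, THF, 0 °C) lets the O8 alkoxide close onto the tert-butyl ester to give the cis-8,12-lactone epoxide F1. LiOH (1 equiv, THF/H2O, 0 °C to rt) opens this α-methylene lactone, and the free carboxylate then opens the epoxide at C6 in an SN2, 5-exo fashion to give, after mild acidification, the 5,8-diol 12,6-lactone F2. Acylation of the less hindered O8 with the mixed anhydride 19 (the C5 hydroxyl is flanked by the fully substituted C4 and by C6) returns to the route at 21.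

Step 9. The process at risk is closure of a five-membered ring by the C6 carbene onto the C1=C10 enoate, or oligomerisation because the open chain does not fold into the strained ring. The fallback sets out from 15. CSA (benzene, 60 °C) closes O8 onto the tert-butyl ester to give the cis-8,12-lactone triene F3, in which the C7 vinyl group and the C9 chain are held cis on a five-membered ring. Ring-closing metathesis of this pre-organised triene (second-generation Grubbs catalyst, toluene, 80 °C) should give the macrocyclic cis-8,12-lactone F4. LiOH (1 equiv, THF/H2O) and then MeI (DMF) open the lactone to the hydroxy methyl ester F5, which is taken through the chemistry of steps 10 and 11 to the epoxy alcohol methyl ester F6 and its angelate F7. The chemistry of step 12, run in wet CH2Cl2 so that methanol is lost in place of isobutene, returns to the route at 21.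

Step 8. The process at risk is poor facial selectivity at the aldehyde, erosion of the syn selectivity through equilibration of the allylchromium geometry, or drift of the aldehyde into conjugation. The fallback sets out from 4. Borylation (B2pin2, Pd2(dba)3, toluene, 50 °C) gives the allylboronate F8 with the same alkene geometry. Allylboration of 13 under chiral phosphoric acid catalysis (the TRIP enantiomer that gives the 8R carbinol, toluene, −30 °C) goes through a closed chair transition state that fixes the syn relationship and returns to the route at 15.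

Further compounds
F1 | step 12 | cis-8,12-lactone epoxide, (5S,6R,7R,8R)-5,6-epoxy-12,8-olide of germacra-1(10)E,4(15),11(13)-trien-14-oic acid methyl ester | C=C1C(=O)O[C@@H]2C/C(C(=O)OC)=C\CCC(=C)[C@@H]3O[C@@H]3[C@H]12
F2 | step 12 | 5,8-diol 12,6-lactone, the 8-O-deacyl analogue of 21 | C=C1C(=O)O[C@H]2[C@H]1[C@H](O)C/C(C(=O)OC)=C\CCC(=C)[C@@H]2O
F3 | step 9 | cis-8,12-lactone triene, the α-methylene-γ-butyrolactone formed from 15 | C=C1C(=O)O[C@H](C/C(C(=O)OC)=C\CCC(=C)C=C)[C@@H]1C=C
F4 | step 9 | macrocyclic cis-8,12-lactone with the (5Z)-diene | C=C1C(=O)O[C@@H]2C/C(C(=O)OC)=C\CCC(=C)/C=C\[C@H]12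
F5 | step 9 | hydroxy methyl ester, the methyl ester analogue of 16 | C=C(C(=O)OC)[C@@H]1[C@H](O)C/C(C(=O)OC)=C\CCC(=C)/C=C\1
F6 | step 9 | epoxy alcohol methyl ester, the methyl ester analogue of 17 | C=C(C(=O)OC)[C@@H]1[C@H](O)C/C(C(=O)OC)=C\CCC(=C)[C@@H]2O[C@H]12
F7 | step 9 | epoxy angelate methyl ester, the methyl ester analogue of 20 | C=C(C(=O)OC)[C@@H]1[C@H](OC(=O)/C(C)=C\C)C/C(C(=O)OC)=C\CCC(=C)[C@@H]2O[C@H]12
F8 | step 8 | tert-butyl (2E)-2-[(4,4,5,5-tetramethyl-1,3,2-dioxaborolan-2-yl)methyl]penta-2,4-dienoate | C=C/C=C(\CB1OC(C)(C)C(C)(C)O1)C(=O)OC(C)(C)C
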